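The two flasks differ in the bath during the first 6.0 h, 40 °C in Saturday's against 60 °C in Friday's, and the earlier readings can show whether that stretch still counts at the end.

| flask | starting material | reagent | temperature | remark | time |
|---|---|---|---|---|---|
| amber | 0.10 M | 0.60 equiv | 35 °C | run made earlier |  |
| blue | 0.10 M | 2.4 equiv | 50 °C | run made earlier |  |
| teal | 0.050 M | 1.2 equiv | 35 °C | run made earlier |  |
| Friday's | 0.10 M | 1.20 equiv |  | at 60 °C throughout | 30 h |
| Saturday's | 0.10 M | 1.20 equiv |  | at 40 °C until 6.0 h, from then on at 60 °C | 30 h |

| run | time / h | target / % | starting material / % |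
|---|---|---|---|
| amber | 5.00 | 12.5 | 0.3 |
| amber | 10.0 | 9.7 | 0 |
| amber | 15.0 | 9.0 | 0.1 |
| amber | 20.0 | 8.0 | 0.6 |
| amber | 25.0 | 8.1 | 0 |
| amber | 30.0 | 7.7 | 0.6 |
| amber | 40.0 | 7.4 | 0 |
| blue | 1.33 | 20.7 | 0.1 |
| blue | 4.00 | 14.9 | 0.3 |
| blue | 6.00 | 14.4 | 0.3 |
| blue | 10.0 | 13.4 | 0 |
| blue | 12.0 | 14.1 | 0 |
| blue | 20.0 | 13.7 | 0.3 |
| blue | 25.0 | 14.0 | 0 |
| teal | 3.00 | 15.0 | 0 |
| teal | 10.0 | 11.4 | 0.1 |
| teal | 15.0 | 9.9 | 0 |
| teal | 25.0 | 7.8 | 0.1 |
| teal | 40.0 | 7.7 | 0.2 |

(readings scatter by 0.5 percentage points)

* which of the two ends with the higher amount of target, in percent of the starting material charged ("neither" if they lie within 2 percentage points) (Friday's / Saturday's / neither)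
* target at the end, in percent of the starting material charged, Friday's
* target at the end, in percent of the starting material charged, Saturday's

- the numbers in the tables scatter by 0.5 percentage points (one standard deviation)

The fastest rung is the consumption of starting material: the teal run shows 0% of it at 3.00 h. Saturday's, at 40 °C, is warmer than the teal run and holds twice its [reagent], so its starting material should be consumed before the change at 6.0 h. The next rung is the sinking of target to a plateau. The amber run still falls from 9.0% at 15.0 h to 7.4% at 40.0 h, while the blue run lies level from 6.00 h, so 30 h ending at 60 °C, warmer than the blue run, should bring Friday's and Saturday's to their plateau.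

The plateau should therefore keep a memory of the temperature at which starting material was consumed. Amber and teal share one [reagent] as charged and their last readings lie together, 7.4% and 7.7%, although teal was charged with half the starting material. The reckoning here therefore divides the plateau by [reagent] as charged, assuming proportion to [reagent], and lets the logarithm run straight with temperature:

amber: 7.4% / 0.0600 M = 1.23 /M

blue: 14.0% / 0.240 M = 0.583 /M

This plateau per unit of [reagent] as charged is the capture number, a selectivity factor of a kind; on that assumption it reads lower in the warmer blue run than in amber.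

Saturday's, at 40 °C: 0.961 /M × 0.120 M = 11.5%

Friday's, at 60 °C: 0.354 /M × 0.120 M = 4.25%

So the reckoning here ends Saturday's 7.3 percentage points above Friday's, against a margin of 2 points.

The forecast, whose numbers this reckoning does not share, gives neither, with 10.5% for Friday's and 10% for Saturday's, and its ground reads: “The temperature path could shift either flask”.

The simulation gives Saturday's as the higher, 12.7% against 5.85% for Friday's.

    starting material + reagent → target (k = 8.60 /M/h, Ea = 50.0 kJ/mol)
    starting material → side product (k = 2.90 /h, Ea = 93.0 kJ/mol)
    target ⇌ isomer of the product (K = 1.20, k = 0.110 /h, Ea = 94.0 kJ/mol, ΔH = −12.0 kJ/mol)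
    (constants at 40 °C)

The temperature programme is the main reason for the gap: Friday's, without that difference, ends at 12.7% instead of 5.85%. At the start of Friday's, starting material goes to side product at 7.6 times its rate to target, against 2.81 times at the first temperature of Saturday's. Read back, the ends give capture numbers of 1.06 /M for Saturday's and 0.487 /M for Friday's, in the order reckoned.

A neighbour of Friday's, charged with 0.025 M of starting material, starts with 0.0300 M of reagent, so the capture number reckoned for 60 °C gives 1.06%. The simulation gives 1.65%.

(Readings and results were computed for an exercise; the scatter is artificial.)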